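The earlier runs and the new flask stem from a simulated flask for substances that don't exist; scatter was added.

The trap in a portioned flask is to set its whole charge of free catalyst against the clock, as if the last portion had not come 9.00 min late.

all flasks: temperature −20 °C

| flask | substrate | coupling partner | free catalyst | remark | time |
|---|---|---|---|---|---|
| gamma | 0.030 M | 0.050 M | 20 µM (in portions, 4) | run made earlier; portions every 3.0 min |  |
| dusk | 0.020 M | 0.200 M | 5.0 µM | everything together at the start | 40 min |
| autumn | 0.020 M | 0.0500 M | 20 µM (in portions, 4) | the portions of free catalyst follow each other after 3.0 min, the first at the start | 40 min |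

gamma run (percent of the substrate charged)

| time / min | product / % | substrate / % |
|---|---|---|
| 0.667 | 0 | 99.3 |
| 1.33 | 0.1 | 99.8 |
| 2.50 | 0.3 | 99.5 |
| 4.00 | 0.9 | 98.5 |
| 8.00 | 3.4 | 97.0 |

(scatter of a reading: 0.3 percentage points)

- which one finishes higher in amount of product, in percent of the substrate charged ("neither" within 2 percentage points) (dusk / autumn / neither)
- amount of product at the end, in percent of the substrate charged, dusk
- amount of product at the end, in percent of the substrate charged, autumn

- the numbers in the tables scatter by 0.3 percentage points (one standard deviation)
- no earlier run changes the charge of free catalyst; that part of a forecast is a guess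

Two views of these flasks stand against each other. Mine is a pseudo-first-order loss of substrate: the logarithm of the fraction left grows in step with the catalyst present, averaged over the run, and the coupling partner does not enter. Averaged over its run, autumn holds 88.8% of its whole charge, and dusk's charge is a quarter of that whole charge. Autumn's mean over dusk's comes to 3.55, and this is the load ratio: the mean catalyst of one flask over that of another, at equal times, which multiplies the logarithm of the fraction of substrate left.

Gamma allows this view. Counted in portion-minutes, its dose grows 3.00 times from 4.00 min to 8.00 min and its product 3.78 times, but the lower reading is 0.9% with a scatter of 0.3 percentage points.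

The forecast reads the same rise as “steeper than proportional, so the data fit roughly second order in free catalyst”, and it counts the partner at first order. It names autumn, with 16% for dusk and 35% for autumn. Those two numbers hold a ratio of logarithms of 2.47, smaller than my load ratio. So we agree on the winner and part on the gap. Gamma gives my view a scale of its own: 3.4% of product, read as lost substrate, at 8.00 min, a dose equal to one portion standing for 15.0 min. Dusk holds one such portion for 40 min, so that scale puts dusk at 8.81% and, by the load ratio, autumn at 27.9%, each lower than the forecast's number. That scale hangs on one reading with a scatter of 0.3 points, so as a second choice I start from the forecast's dusk, and the load ratio then puts autumn at 46.1%, not at its 35%.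

    substrate + catalyst intermediate C ⇌ idle complex, settled at all times (K = 180 /M, ΔH = −33.0 kJ/mol)
    catalyst intermediate B ⇌ by-product + catalyst intermediate C (K = 0.00390 M, k = 50.0 /min, Ea = 54.0 kJ/mol, ΔH = −19.0 kJ/mol)
    coupling partner + catalyst intermediate A → catalyst intermediate B (k = 1300 /M/min, Ea = 37.0 kJ/mol)
    catalyst intermediate C → free catalyst + product (k = 220 /min, Ea = 64.0 kJ/mol)
    substrate + free catalyst → catalyst intermediate A (k = 2700 /M/min, Ea = 42.0 kJ/mol)
    (constants at −20 °C)

Autumn finishes ahead, at 42.5% against 15.3% for dusk, so the forecast stands 7.5 points low on autumn. Its partner term has its ground at the low partner charge: autumn has a quarter of dusk's partner, and at the end intermediate A holds 19.6% of its catalyst, more than the 5.77% in dusk. Carried from dusk's result, the load ratio gives autumn 44.5%. The neighbour of dusk charged with 1.2 × 10⁻⁵ M has a load ratio of 2.40, which gives 32.9%, and that flask stood at 34.9%.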